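**Retrosynthetic overview**
- The C5 aldehyde of the target (5-formyl-δ-tocotrienol) is removed first, by ortho-formylation of the C6 phenol; the phenol is then masked as its triisopropylsilyl ether.
- Key disconnection: O1–C8a and C8–CH3 in one operation. The route rests on O1 and the C8 methyl sitting on neighbouring benzene carbons (C8a, C8), with C8a flanked on its other side by C4a, which carries the C4–C3 tether to the tertiary carbinol C2. A C8–C8a aryne can thus be closed by the tethered alkoxide at C8a and the C8 carbanion methylated.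
- The aryne precursor, a (3R)-tertiary alcohol carrying a 2-fluoro-5-silyloxyphenyl group, comes from a B-alkyl Suzuki coupling of silylated 3-bromo-4-fluorophenol with the 9-BBN adduct of (R)-geranyllinalool.
- (R)-Geranyllinalool comes from geranylgeraniol by Sharpless epoxidation (sets the only stereocentre), iodination and zinc ring opening.
- Ring order: the benzene ring is bought; the pyran ring is the only ring formed, in the key step.

Key step: step 6

Remark: chroman numbering (O1, C2, C3, C4, C4a, C5 to C8, C8a) is used for the ring atoms throughout, also in open-chain precursors; geranylgeraniol, 3-bromo-4-fluorophenol and iodomethane are taken as commercial.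

**Step 1**
Reactants: 1 (2E,6E,10E)-geranylgeraniol
Product: 2 (2R,3R)-2,3-epoxygeranylgeraniol
Conditions: Ti(OiPr)4 (cat.), D-(−)-diethyl tartrate (cat.), t-BuOOH, 4 Å MS, CH2Cl2, −20 °C
Reagents that add atoms: tert-butyl hydroperoxide, CC(C)(C)OO
Why: Sharpless asymmetric epoxidation touches only the allylic C2=C3 alkene, and the D-(−)-tartrate ligand should deliver oxygen to the face that gives the (2R,3R)-epoxide (the mirror image of the (2S,3S)-epoxide that geraniol-type alcohols give with L-(+)-tartrate), which sets the future chroman C2 as R.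

**Step 2**
Reactants: 2 (2R,3R)-2,3-epoxygeranylgeraniol
Product: 3 (2S,3R)-2-(iodomethyl)-3-methyl-3-[(3E,7E)-4,8,12-trimethyltrideca-3,7,11-trien-1-yl]oxirane
Conditions: I2, PPh3, imidazole, CH2Cl2, 0 °C
Reagents that add atoms: iodine, II
Why: Appel-type (Garegg–Samuelsson) iodination displaces the activated primary hydroxyl by iodide at C1 under buffered conditions, so neither epoxide carbon is touched (the descriptor at C2 changes only because CH2I outranks the ring carbon).

**Step 3**
Reactants: 3 (2S,3R)-2-(iodomethyl)-3-methyl-3-[(3E,7E)-4,8,12-trimethyltrideca-3,7,11-trien-1-yl]oxirane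
Product: 4 (3R,6E,10E)-3,7,11,15-tetramethylhexadeca-1,6,10,14-tetraen-3-ol [(R)-geranyllinalool]
Conditions: Zn dust, EtOH, reflux
Reagents that add atoms: none
Why: zinc inserts into the C–I bond and the organozinc undergoes β-elimination with cleavage of the epoxide C2–O bond (reductive ring opening of a 2,3-epoxy iodide), which forms the vinyl group and leaves the C3–O bond, and thus the R configuration, untouched.

**Step 4**
Reactants: 5 3-bromo-4-fluorophenol
Product: 6 (3-bromo-4-fluorophenoxy)triisopropylsilane
Conditions: TIPSCl, imidazole, DMF, rt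
Reagents that add atoms: chlorotriisopropylsilane, CC(C)[Si](Cl)(C(C)C)C(C)C
Why: imidazole-promoted O-silylation of a phenol is routine and installs the bulky, non-coordinating ether needed in step 6.

**Step 5**
Reactants: 4 (3R,6E,10E)-3,7,11,15-tetramethylhexadeca-1,6,10,14-tetraen-3-ol; 6 (3-bromo-4-fluorophenoxy)triisopropylsilane
Product: 8 (3R,6E,10E)-1-[2-fluoro-5-(triisopropylsilyloxy)phenyl]-3,7,11,15-tetramethylhexadeca-6,10,14-trien-3-ol, via B-alkyl-9-BBN adduct 7 (not isolated)
Conditions: 9-BBN (2.2 equiv), THF, 0 °C → rt; then 6, PdCl2(dppf) (cat.), aq. K3PO4, THF/DMF, 50 °C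
Reagents that add atoms: none
Why: 9-BBN hydroborates the terminal vinyl group at C1 far faster than the three trisubstituted alkenes (the excess allows for slow consumption by the tertiary hydroxyl), and the B-alkyl Suzuki–Miyaura coupling then joins C1 to the bromine-bearing carbon of 6 without touching the C–F bond or the stereocentre.

**Step 6**
Reactants: 8 (3R,6E,10E)-1-[2-fluoro-5-(triisopropylsilyloxy)phenyl]-3,7,11,15-tetramethylhexadeca-6,10,14-trien-3-ol; 9 iodomethane
Product: 13 O-triisopropylsilyl-δ-tocotrienol, via C8-lithiated fluoroarene alkoxide 10 (not isolated), via C8–C8a aryne alkoxide 11 (not isolated), via 8-lithiochroman 12 (not isolated)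
Conditions: s-BuLi (2.05 equiv), THF (0.02 M), −78 °C; warm to −20 °C; then MeI (excess), −78 °C → rt
Reagents that add atoms: iodomethane (compound 9), CI
Why: Proposed new method: s-BuLi first forms the lithium alkoxide and then removes C8–H, the only hydrogen ortho to fluorine (10); on warming, loss of LiF gives the C8–C8a aryne 11, the tethered alkoxide adds to C8a and closes the pyran ring (O1–C8a) in a 6-exo-dig mode, and the C8 aryllithium 12 left behind is alkylated by iodomethane (C8–CH3). The closest known reaction type is the base-mediated cyclisation of aryne-tethered alkoxides, amides and organolithiums to chromans, indolines and related rings, in some cases with electrophilic capture of the new aryllithium; the pairing of a tertiary alkoxide nucleophile with a methyl quench in one flask is the untested part. No stereocentre is created: the C2–O bond is never broken, so the R configuration from step 1 is carried into the ring. Site selectivity of the lithiation rests on the acidifying fluorine and on the bulky, non-coordinating triisopropylsilyl ether, which shields C5–H and C7–H; regioselectivity of the addition is fixed by the tether, which can reach C8a but not C8. An alkyllithium is chosen because a lithium amide would leave an N–H acid of similar strength that could protonate 12 before the methyl quench, and high dilution with close to two equivalents of base should hold back intermolecular addition of organolithiums to the aryne.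

**Step 7**
Reactants: 13 O-triisopropylsilyl-δ-tocotrienol
Product: 14 δ-tocotrienol
Conditions: Bu4NF, THF, 0 °C
Reagents that add atoms: none
Why: fluoride-mediated desilylation cleaves the aryl Si–O bond and should leave the chroman ether and the trisubstituted alkenes untouched.

**Step 8**
Reactants: 14 δ-tocotrienol
Product: 15 (2R)-6-hydroxy-2,8-dimethyl-2-[(3E,7E)-4,8,12-trimethyltrideca-3,7,11-trien-1-yl]chromane-5-carbaldehyde (5-formyl-δ-tocotrienol)
Conditions: MgCl2, Et3N, (CH2O)n, MeCN, reflux
Reagents that add atoms: paraformaldehyde (formaldehyde unit), C=O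
Why: in the Casnati–Skattebøl ortho-formylation the magnesium phenoxide delivers formaldehyde to an ortho carbon and a second formaldehyde oxidises the benzylic alkoxide by hydride transfer; of the two ortho positions C5 is expected to be preferred because attack there passes through a dienone that keeps the ring-fusion C4a=C8a double bond (bond fixation by the fused pyran ring).

**Compound list**
1 | (2E,6E,10E)-geranylgeraniol | CC(C)=CCC/C(C)=C/CC/C(C)=C/CC/C(C)=C/CO | starting material
2 | (2R,3R)-2,3-epoxygeranylgeraniol, [(2R,3R)-3-methyl-3-[(3E,7E)-4,8,12-trimethyltrideca-3,7,11-trien-1-yl]oxiran-2-yl]methanol | CC(C)=CCC/C(C)=C/CC/C(C)=C/CC[C@@]1(C)O[C@@H]1CO | intermediate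
3 | (2S,3R)-2-(iodomethyl)-3-methyl-3-[(3E,7E)-4,8,12-trimethyltrideca-3,7,11-trien-1-yl]oxirane | CC(C)=CCC/C(C)=C/CC/C(C)=C/CC[C@@]1(C)O[C@@H]1CI | intermediate
4 | (3R,6E,10E)-3,7,11,15-tetramethylhexadeca-1,6,10,14-tetraen-3-ol, (R)-geranyllinalool | CC(C)=CCC/C(C)=C/CC/C(C)=C/CC[C@@](C)(O)C=C | intermediate
5 | 3-bromo-4-fluorophenol | Oc1ccc(F)c(Br)c1 | starting material
6 | (3-bromo-4-fluorophenoxy)triisopropylsilane | CC(C)[Si](Oc1ccc(F)c(Br)c1)(C(C)C)C(C)C | intermediate
7 | (3S,6E,10E)-1-(9-borabicyclo[3.3.1]nonan-9-yl)-3,7,11,15-tetramethylhexadeca-6,10,14-trien-3-ol (hydroxyl shown free) | CC(C)=CCC/C(C)=C/CC/C(C)=C/CC[C@@](C)(O)CCB1C2CCCC1CCC2 | intermediate (not isolated)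
8 | (3R,6E,10E)-1-[2-fluoro-5-(triisopropylsilyloxy)phenyl]-3,7,11,15-tetramethylhexadeca-6,10,14-trien-3-ol | CC(C)=CCC/C(C)=C/CC/C(C)=C/CC[C@@](C)(O)CCc1cc(O[Si](C(C)C)(C(C)C)C(C)C)ccc1F | intermediate
9 | iodomethane | CI | starting material
10 | lithium (3R,6E,10E)-1-[2-fluoro-3-lithio-5-(triisopropylsilyloxy)phenyl]-3,7,11,15-tetramethylhexadeca-6,10,14-trien-3-olate | CC(C)=CCC/C(C)=C/CC/C(C)=C/CC[C@@](C)(O[Li])CCc1cc(O[Si](C(C)C)(C(C)C)C(C)C)cc([Li])c1F | intermediate (not isolated)
11 | lithium (3R,6E,10E)-1-[2,3-didehydro-5-(triisopropylsilyloxy)phenyl]-3,7,11,15-tetramethylhexadeca-6,10,14-trien-3-olate (C8–C8a aryne) | CC(C)=CCC/C(C)=C/CC/C(C)=C/CC[C@@](C)(O[Li])CCC1=CC(O[Si](C(C)C)(C(C)C)C(C)C)=CC#C1 | intermediate (not isolated)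
12 | (2R)-8-lithio-2-methyl-2-[(3E,7E)-4,8,12-trimethyltrideca-3,7,11-trien-1-yl]-6-(triisopropylsilyloxy)chromane | CC(C)=CCC/C(C)=C/CC/C(C)=C/CC[C@]1(C)CCc2cc(O[Si](C(C)C)(C(C)C)C(C)C)cc([Li])c2O1 | intermediate (not isolated)
13 | O-triisopropylsilyl-δ-tocotrienol, (2R)-2,8-dimethyl-2-[(3E,7E)-4,8,12-trimethyltrideca-3,7,11-trien-1-yl]-6-(triisopropylsilyloxy)chromane | CC(C)=CCC/C(C)=C/CC/C(C)=C/CC[C@]1(C)CCc2cc(O[Si](C(C)C)(C(C)C)C(C)C)cc(C)c2O1 | intermediate
14 | δ-tocotrienol, (2R)-2,8-dimethyl-2-[(3E,7E)-4,8,12-trimethyltrideca-3,7,11-trien-1-yl]chroman-6-ol | CC(C)=CCC/C(C)=C/CC/C(C)=C/CC[C@]1(C)CCc2cc(O)cc(C)c2O1 | intermediate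
15 | (2R)-6-hydroxy-2,8-dimethyl-2-[(3E,7E)-4,8,12-trimethyltrideca-3,7,11-trien-1-yl]chromane-5-carbaldehyde | CC(C)=CCC/C(C)=C/CC/C(C)=C/CC[C@]1(C)CCc2c(C=O)c(O)cc(C)c2O1 | target

**Step count and risks**
Total steps: 8. Longest linear sequence: 7 (steps 1, 2, 3, 5, 6, 7, 8 from geranylgeraniol); step 4 is a one-step side branch.

Steps most likely to fail:

1. Step 6 (key step). The aggregated lithium tertiary alkoxide may add to the aryne too slowly, so that intermolecular capture of the aryne by organolithium species, or proton capture at C8 before methylation, takes over. The fallback splits the one-flask step into two known operations. Setting out from 8, excess lithium 2,2,6,6-tetramethylpiperidide (THF, −78 °C → 0 °C) would carry out the aryne ring closure without trapping, the amine formed protonating C8, to give (2R)-2-methyl-2-[(3E,7E)-4,8,12-trimethyltrideca-3,7,11-trien-1-yl]-6-(triisopropylsilyloxy)chromane F1. Ortho-lithiation of F1 directed by the ring oxygen O1 (s-BuLi, TMEDA, THF, −78 °C; C5–H and C7–H stay shielded by the silyl ether) followed by iodomethane 9 would then give 13, where the route is rejoined.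

2. Step 8. Formylation may also occur at C7, the other carbon ortho to the phenol, so regioselectivity may be insufficient. The fallback fixes the position through a halide. Setting out from 14, the morpholine–iodine complex (CH2Cl2/MeOH, 0 °C) should iodinate the ring, preferentially at C5 under the same bond-fixation control, to give (2R)-5-iodo-2,8-dimethyl-2-[(3E,7E)-4,8,12-trimethyltrideca-3,7,11-trien-1-yl]chroman-6-ol F2, from which any 7-iodo isomer can be removed. Deprotonation and iodine–lithium exchange (t-BuLi, 3 equiv, THF, −78 °C) and a DMF quench would then give 15 directly.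

3. Step 5. The free tertiary hydroxyl may consume borane or slow the hydroboration, and protodeboronation may outrun transmetalation of the hindered alkylborane. The fallback forms the same C–C bond by a Heck reaction. Setting out from 4 and 6, Pd(OAc)2, P(o-tol)3 and Et3N in DMF at 90 °C should give (1E,3R,6E,10E)-1-[2-fluoro-5-(triisopropylsilyloxy)phenyl]-3,7,11,15-tetramethylhexadeca-1,6,10,14-tetraen-3-ol F3; no β-hydrogen is available on the carbinol side. Diimide (2-nitrobenzenesulfonyl hydrazide, Et3N, CH2Cl2, rt) would then reduce only the disubstituted alkene and give 8.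

**Further compounds**
F1 | step 6 | (2R)-2-methyl-2-[(3E,7E)-4,8,12-trimethyltrideca-3,7,11-trien-1-yl]-6-(triisopropylsilyloxy)chromane | CC(C)=CCC/C(C)=C/CC/C(C)=C/CC[C@]1(C)CCc2cc(O[Si](C(C)C)(C(C)C)C(C)C)ccc2O1
F2 | step 8 | (2R)-5-iodo-2,8-dimethyl-2-[(3E,7E)-4,8,12-trimethyltrideca-3,7,11-trien-1-yl]chroman-6-ol | CC(C)=CCC/C(C)=C/CC/C(C)=C/CC[C@]1(C)CCc2c(I)c(O)cc(C)c2O1
F3 | step 5 | (1E,3R,6E,10E)-1-[2-fluoro-5-(triisopropylsilyloxy)phenyl]-3,7,11,15-tetramethylhexadeca-1,6,10,14-tetraen-3-ol | CC(C)=CCC/C(C)=C/CC/C(C)=C/CC[C@@](C)(O)/C=C/c1cc(O[Si](C(C)C)(C(C)C)C(C)C)ccc1F
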